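**Retrosynthetic overview**

1. The hexamer is cut at the ring B–ring C methylene (Mannich-base / ortho-quinone methide alkylation) into a ring A–CH2–ring B dimer and a ring C–D–E–F tetramer. The tetramer comes from a symmetric C–D–E trimer (bis-Mannich base of butyrylphloroglucinol plus two monomers) and the Mannich base of ring F.
2. Ring A (C1 = the carbonyl between the butanoyl-bearing C2 and the bridge-bearing C6; C4 = the gem-dimethyl carbon) is never handled as a monomer. It is annulated onto ring B in one flask by a [4+2] double acyl transfer between a chroman-2-one and 3,3-dimethyl-6-propylpyran-2,4-dione. The chromanone is ring B fused to a temporary lactone made with acrylic acid, which supplies the bridge CH2, C6 and C1. The pyrandione supplies C2–C5 with the gem-dimethyl and butanoyl groups in place.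
3. Enabling feature: the ring-B phenol oxygen ortho to the bridge sits 1,5 to C1 of ring A (O–C(aryl)–C(aryl)–CH2–C6–C1). C1 can therefore be carried as an aryl lactone carbonyl with the ring-B phenoxide as built-in leaving group. The quaternary C4 leaves C2, flanked by the C3 and butanoyl carbonyls, as the only carbon nucleophile that reaches C1; its attack closes ring A and frees the ring-B hydroxyl.
4. Ring order: rings B–F are bought or made as acylphloroglucinols; the temporary pyranone (step 2) and lactone (step 3) rings are made and both are opened as ring A closes (step 4); steps 5–11 only form CH2 bridges.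

Key step: step 4

Assumption 1: the lactone of step 3 is drawn closed onto the hydroxyl between the new side chain and the butanoyl group (8-butanoyl isomer). Closure onto the other ortho hydroxyl would give the 6-butanoyl isomer, which opens to the same ring-B pattern in step 4, so both isomers lead to the same dimer.

Assumption 2: ring A is written throughout in the enol tautomer of the target SMILES; the target is achiral.

**Step 1**
Reactants: 1 ethyl 2,2-dimethyl-3-oxobutanoate
Product: 2 ethyl 2,2-dimethyl-3,5-dioxooctanoate
Conditions: butyryl chloride, MgBr2·OEt2 (2.5 equiv), i-Pr2NEt (3 equiv), CH2Cl2, 0 → 23 °C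
Reagents that add atoms: butyryl chloride, CCCC(=O)Cl
Why: the acetyl methyl group is the only enolisable position of 1 (C2 is quaternary), and MgBr2-mediated soft enolisation with C-acylation by the acid chloride (direct Claisen-type ketone acylation) should stop at the magnesium 1,3-diketonate while avoiding the retro-Claisen cleavage that alkoxide bases would cause.

**Step 2**
Reactants: 2 ethyl 2,2-dimethyl-3,5-dioxooctanoate
Product: 3 3,3-dimethyl-6-propyl-2H-pyran-2,4(3H)-dione
Conditions: conc. H2SO4, 0 → 23 °C; ice-water
Reagents that add atoms: none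
Why: acid-mediated enol lactonisation (the classical closure of 3,5-dioxo esters to pyranones) should let the C5 enol oxygen close onto the ester in a 6-exo-trig manner helped by the gem-dimethyl group, with sulfuric acid taking up the ethanol so that the non-enolisable pyran-2,4-dione does not reopen.

**Step 3**
Reactants: 4 1-(2,4,6-trihydroxyphenyl)butan-1-one (butyrylphloroglucinol); 5 acrylic acid
Product: 7 8-butanoyl-5,7-dihydroxychroman-2-one, via arylpropanoic acid 6 (not isolated)
Conditions: Amberlyst 15, toluene–1,4-dioxane, 100 °C, −H2O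
Reagents that add atoms: none
Why: Friedel–Crafts conjugate addition (hydroarylation) of acrylic acid at one of the two equivalent free ring positions followed by lactonisation, as in the sulfonic-acid-resin synthesis of hydroxydihydrocoumarins from polyphenols, should give the lactone, and acylation of one phenol oxygen lowers the reactivity of the last ring position toward a second annulation.

**Step 4**
Reactants: 7 8-butanoyl-5,7-dihydroxychroman-2-one; 3 3,3-dimethyl-6-propyl-2H-pyran-2,4(3H)-dione
Product: 10 2-butanoyl-6-[(3-butanoyl-2,4,6-trihydroxyphenyl)methyl]-3,5-dihydroxy-4,4-dimethylcyclohexa-2,5-dien-1-one, via trilithium lactone enolate 8 (not isolated), via 3-acyl lactone 9 (not isolated)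
Conditions: LiN(SiMe3)2 (3.05 equiv), THF–DMPU, −78 °C; added to 3 (1.1 equiv), THF, −78 °C; −78 → 40 °C; 1 M HCl
Reagents that add atoms: none
Why: LiN(SiMe3)2 forms the two lithium phenoxides and then the lactone enolate 8, whose carbon (future C6 of ring A) attacks the lactone carbonyl of the enol lactone 3 in a crossed Claisen acylation, so that the pyranone opens and 9 carries the new chain as its lithium 1,3-diketonate (C5–C6 bond made, C2 unveiled as nucleophile). On warming, the diketonate carbon C2 adds to the aryl lactone carbonyl (future C1) and the ring-B phenoxide leaves, a Dieckmann-type O-to-C acyl transfer that closes ring A by a 6-exo-trig attack. The closest known reaction types are the domino crossed-Claisen/Dieckmann condensation with activated (enol and aryl) esters, the Claisen cyclisation of 3,5,7-triketo esters and their pyranone forms to acylphloroglucinols, and the Baker–Venkataraman acyl transfer. No stereocentre is set: C3 of 9 is racemic and labile and becomes the sp2 carbon C6. The step needs three selectivities: deprotonation of the lactone CH2 and not the butanoyl CH2 (the ketone is conjugated with two phenoxides and behaves as a vinylogous carboxylate, whereas the lactone carbonyl is insulated from them); C-acylation over proton transfer (the enolate is run into 3 so that it meets little of the acidic 9); and Claisen over aldol closure (C4 blocks enolisation between the two ketones, aldol adducts are reversible, and the enolised triketone anion of 10 is the thermodynamic sink).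

**Step 5**
Reactants: 4 1-(2,4,6-trihydroxyphenyl)butan-1-one
Product: 12 1-[3,5-bis[(dimethylamino)methyl]-2,4,6-trihydroxyphenyl]butan-1-one, via mono-Mannich base 11 (not isolated)
Conditions: aq. CH2O (2.2 equiv), aq. Me2NH (2.2 equiv), EtOH, 0 → 23 °C
Reagents that add atoms: formaldehyde, C=O; dimethylamine, CNC
Why: double Mannich aminomethylation of the two equivalent nucleophilic ring positions should give a product with no free ring carbon, which therefore cannot self-condense.

**Step 6**
Reactants: 12 1-[3,5-bis[(dimethylamino)methyl]-2,4,6-trihydroxyphenyl]butan-1-one; 4 1-(2,4,6-trihydroxyphenyl)butan-1-one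
Product: 14 1-[3,5-bis[(3-butanoyl-2,4,6-trihydroxyphenyl)methyl]-2,4,6-trihydroxyphenyl]butan-1-one (symmetric ring C–D–E trimer), via aminomethyl dimer 13 (not isolated)
Conditions: 4 (8 equiv), AcOH (cat.), 1,4-dioxane–H2O, 80 °C
Reagents that add atoms: none
Why: loss of dimethylamine gives an ortho-quinone methide that is captured at carbon by the acylphloroglucinol (Mannich-base amine exchange, Michael addition to an ortho-quinone methide), twice, and the large excess of 4 should make each quinone methide meet a monomer and not a product molecule.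

**Step 7**
Reactants: 15 2-methylbenzene-1,3,5-triol
Product: 16 1-(2,4,6-trihydroxy-3-methylphenyl)butan-1-one (ring F)
Conditions: butyryl chloride, AlCl3, PhNO2–CH2Cl2, 0 → 60 °C; aq. HCl
Reagents that add atoms: butyryl chloride, CCCC(=O)Cl
Why: Friedel–Crafts acylation at one of the two equivalent free positions of the electron-rich ring should stop after one acyl group, which deactivates the ring.

**Step 8**
Reactants: 16 1-(2,4,6-trihydroxy-3-methylphenyl)butan-1-one
Product: 17 1-[3-[(dimethylamino)methyl]-2,4,6-trihydroxy-5-methylphenyl]butan-1-one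
Conditions: aq. CH2O, aq. Me2NH, EtOH, 0 → 23 °C
Reagents that add atoms: formaldehyde, C=O; dimethylamine, CNC
Why: Mannich aminomethylation can only occur at the single remaining ring position.

**Step 9**
Reactants: 14 symmetric ring C–D–E trimer; 17 1-[3-[(dimethylamino)methyl]-2,4,6-trihydroxy-5-methylphenyl]butan-1-one
Product: 18 ring C–D–E–F tetramer with one free position on ring C
Conditions: 14 (3 equiv), AcOH (cat.), 1,4-dioxane–H2O, 80 °C
Reagents that add atoms: none
Why: ortho-quinone methide alkylation as in step 6, in which the trimer offers two equivalent terminal ring positions and is used in excess so that monoalkylation should dominate and unreacted 14 can be recovered.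

**Step 10**
Reactants: 18 ring C–D–E–F tetramer
Product: 19 ring C–D–E–F tetramer with a (dimethylamino)methyl group on ring C
Conditions: aq. CH2O, aq. Me2NH, EtOH–THF, 0 → 23 °C
Reagents that add atoms: formaldehyde, C=O; dimethylamine, CNC
Why: Mannich aminomethylation at the only unsubstituted ring carbon of 18 (terminal ring C) should give a Mannich base that cannot self-condense.

**Step 11**
Reactants: 10 ring A–CH2–ring B dimer; 19 aminomethylated ring C–D–E–F tetramer
Product: 20 CNP0309827.0 (target hexamer)
Conditions: AcOH (cat.), 1,4-dioxane–H2O, 60–80 °C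
Reagents that add atoms: none
Why: the ortho-quinone methide generated on ring C should be captured by the only free carbon of 10 (ring B), since ring A has no unsubstituted nucleophilic carbon (convergent Mannich-base alkylation).

**Compound list**

1 | ethyl 2,2-dimethyl-3-oxobutanoate | CCOC(=O)C(C)(C)C(C)=O | starting material
2 | ethyl 2,2-dimethyl-3,5-dioxooctanoate | CCCC(=O)CC(=O)C(C)(C)C(=O)OCC | intermediate
3 | 3,3-dimethyl-6-propyl-2H-pyran-2,4(3H)-dione | CCCC1=CC(=O)C(C)(C)C(=O)O1 | intermediate
4 | 1-(2,4,6-trihydroxyphenyl)butan-1-one | CCCC(=O)c1c(O)cc(O)cc1O | starting material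
5 | acrylic acid | C=CC(=O)O | starting material
6 | 3-(3-butanoyl-2,4,6-trihydroxyphenyl)propanoic acid | CCCC(=O)c1c(O)cc(O)c(CCC(=O)O)c1O | intermediate
7 | 8-butanoyl-5,7-dihydroxychroman-2-one | O=C1CCc2c(O)cc(O)c(C(=O)CCC)c2O1 | intermediate
8 | trilithium salt of 7 (lactone enolate, both phenols as lithium phenoxides) | [Li+].[Li+].[Li+].CCCC(=O)c1c([O-])cc([O-])c2CC=C([O-])Oc12 | intermediate
9 | 8-butanoyl-3-(2,2-dimethyl-3,5-dioxooctanoyl)-5,7-dihydroxychroman-2-one (racemic at C3, present as its lithium salt) | CCCC(=O)CC(=O)C(C)(C)C(=O)C1Cc2c(O)cc(O)c(C(=O)CCC)c2OC1=O | intermediate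
10 | 2-butanoyl-6-[(3-butanoyl-2,4,6-trihydroxyphenyl)methyl]-3,5-dihydroxy-4,4-dimethylcyclohexa-2,5-dien-1-one | CCCC(=O)C1=C(O)C(C)(C)C(O)=C(Cc2c(O)cc(O)c(C(=O)CCC)c2O)C1=O | intermediate
11 | 1-[3-[(dimethylamino)methyl]-2,4,6-trihydroxyphenyl]butan-1-one | CCCC(=O)c1c(O)cc(O)c(CN(C)C)c1O | intermediate
12 | 1-[3,5-bis[(dimethylamino)methyl]-2,4,6-trihydroxyphenyl]butan-1-one | CCCC(=O)c1c(O)c(CN(C)C)c(O)c(CN(C)C)c1O | intermediate
13 | 1-[3-[(3-butanoyl-2,4,6-trihydroxyphenyl)methyl]-5-[(dimethylamino)methyl]-2,4,6-trihydroxyphenyl]butan-1-one | CCCC(=O)c1c(O)c(CN(C)C)c(O)c(Cc2c(O)cc(O)c(C(=O)CCC)c2O)c1O | intermediate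
14 | 1-[3,5-bis[(3-butanoyl-2,4,6-trihydroxyphenyl)methyl]-2,4,6-trihydroxyphenyl]butan-1-one | CCCC(=O)c1c(O)cc(O)c(Cc2c(O)c(Cc3c(O)cc(O)c(C(=O)CCC)c3O)c(O)c(C(=O)CCC)c2O)c1O | intermediate
15 | 2-methylbenzene-1,3,5-triol | Cc1c(O)cc(O)cc1O | starting material
16 | 1-(2,4,6-trihydroxy-3-methylphenyl)butan-1-one | CCCC(=O)c1c(O)cc(O)c(C)c1O | intermediate
17 | 1-[3-[(dimethylamino)methyl]-2,4,6-trihydroxy-5-methylphenyl]butan-1-one | CCCC(=O)c1c(O)c(CN(C)C)c(O)c(C)c1O | intermediate
18 | ring C–D–E–F tetramer (three butanoylphloroglucinol rings and the methylated ring F joined by CH2, one free position on ring C) | CCCC(=O)c1c(O)cc(O)c(Cc2c(O)c(Cc3c(O)c(Cc4c(O)c(C)c(O)c(C(=O)CCC)c4O)c(O)c(C(=O)CCC)c3O)c(O)c(C(=O)CCC)c2O)c1O | intermediate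
19 | tetramer 18 with a (dimethylamino)methyl group at the free position of ring C | CCCC(=O)c1c(O)c(CN(C)C)c(O)c(Cc2c(O)c(Cc3c(O)c(Cc4c(O)c(C)c(O)c(C(=O)CCC)c4O)c(O)c(C(=O)CCC)c3O)c(O)c(C(=O)CCC)c2O)c1O | intermediate
20 | CNP0309827.0 | CCCC(=O)C1=C(O)C(C)(C)C(O)=C(Cc2c(O)c(Cc3c(O)c(Cc4c(O)c(Cc5c(O)c(Cc6c(O)c(C)c(O)c(C(=O)CCC)c6O)c(O)c(C(=O)CCC)c5O)c(O)c(C(=O)CCC)c4O)c(O)c(C(=O)CCC)c3O)c(O)c(C(=O)CCC)c2O)C1=O | target

**Count**

Total steps: 11. Longest linear sequence: 5 steps (5 → 6 → 9 → 10 → 11, or equally 7 → 8 → 9 → 10 → 11).

**Steps most likely to fail**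

Step 4. The base may also deprotonate the butanoyl CH2, the first-formed 3-acyl lactone may give up its acidic proton to unreacted enolate so that acylation stalls, or the acyl group may be transferred to phenoxide oxygen instead of carbon. Fallback: ring A is closed on its own by the same Claisen bond formation and then joined to ring B through a Mannich base. The fallback sets out from 3 and comes back at 10. Ring opening of 3 with the lithium enolate of methyl acetate (LiN(i-Pr)2, MeOAc, THF, −78 °C) should give methyl 4,4-dimethyl-3,5,7-trioxodecanoate F1. Claisen cyclisation of its diketone carbon onto the ester (NaH or KOt-Bu, THF) should give 2-butanoyl-3,5-dihydroxy-4,4-dimethylcyclohexa-2,5-dien-1-one F2. Mannich reaction (CH2O, Me2NH) should give 2-butanoyl-6-[(dimethylamino)methyl]-3,5-dihydroxy-4,4-dimethylcyclohexa-2,5-dien-1-one F3. Heating F3 with an excess of 4 (AcOH cat., dioxane–H2O) should give 10.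

Step 11. Capture of a hindered quinone methide by a large, poorly soluble nucleophile may be slow, which leaves time for exchange of methylene bridges between rings and gives mixtures of oligomers. Fallback: the order of assembly is changed so that the chain grows outward from the dimer with the partner always in excess, and the last bond is made to the small monomer 16. The fallback sets out from 10 and comes back at 20. Mannich reaction of 10 should give the ring-B aminomethyl dimer F4. Heating F4 with an excess of 14 should give the ring A–B–C–D–E pentamer F5. Mannich reaction at the free position of ring E should give the aminomethyl pentamer F6. Heating F6 with a large excess of 16 should give 20.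

Step 3. The acyl-deactivated ring may not add to acrylic acid, the acid may instead acylate the ring and lead to a chroman-4-one, or a second annulation may take place at the last free position. Fallback: the three carbons are brought in by a three-component condensation with formaldehyde and Meldrum's acid. The fallback sets out from 4 and comes back at 7. Reaction of 4 with CH2O and 2,2-dimethyl-1,3-dioxane-4,6-dione (Et3N cat., MeCN, 23 °C) should give 5-[(3-butanoyl-2,4,6-trihydroxyphenyl)methyl]-2,2-dimethyl-1,3-dioxane-4,6-dione F7. Heating in pyridine should lactonise it to 8-butanoyl-5,7-dihydroxy-2-oxochromane-3-carboxylic acid F8 (racemic), which should decarboxylate under the same conditions to 7.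

**Further compounds**

F1 | step 4 | methyl 4,4-dimethyl-3,5,7-trioxodecanoate | COC(=O)CC(=O)C(C)(C)C(=O)CC(=O)CCC
F2 | step 4 | 2-butanoyl-3,5-dihydroxy-4,4-dimethylcyclohexa-2,5-dien-1-one | CCCC(=O)C1=C(O)C(C)(C)C(O)=CC1=O
F3 | step 4 | 2-butanoyl-6-[(dimethylamino)methyl]-3,5-dihydroxy-4,4-dimethylcyclohexa-2,5-dien-1-one | CCCC(=O)C1=C(O)C(C)(C)C(O)=C(CN(C)C)C1=O
F4 | step 11 | dimer 10 with a (dimethylamino)methyl group at the free position of ring B | CCCC(=O)C1=C(O)C(C)(C)C(O)=C(Cc2c(O)c(CN(C)C)c(O)c(C(=O)CCC)c2O)C1=O
F5 | step 11 | ring A–B–C–D–E pentamer with one free position on ring E | CCCC(=O)C1=C(O)C(C)(C)C(O)=C(Cc2c(O)c(Cc3c(O)c(Cc4c(O)c(Cc5c(O)cc(O)c(C(=O)CCC)c5O)c(O)c(C(=O)CCC)c4O)c(O)c(C(=O)CCC)c3O)c(O)c(C(=O)CCC)c2O)C1=O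
F6 | step 11 | pentamer F5 with a (dimethylamino)methyl group at the free position of ring E | CCCC(=O)C1=C(O)C(C)(C)C(O)=C(Cc2c(O)c(Cc3c(O)c(Cc4c(O)c(Cc5c(O)c(CN(C)C)c(O)c(C(=O)CCC)c5O)c(O)c(C(=O)CCC)c4O)c(O)c(C(=O)CCC)c3O)c(O)c(C(=O)CCC)c2O)C1=O
F7 | step 3 | 5-[(3-butanoyl-2,4,6-trihydroxyphenyl)methyl]-2,2-dimethyl-1,3-dioxane-4,6-dione | CCCC(=O)c1c(O)cc(O)c(CC2C(=O)OC(C)(C)OC2=O)c1O
F8 | step 3 | 8-butanoyl-5,7-dihydroxy-2-oxochromane-3-carboxylic acid (racemic) | CCCC(=O)c1c(O)cc(O)c2CC(C(=O)O)C(=O)Oc12
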